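Ring A is built last, by a Dötz benzannulation onto a finished ring C. In the target, ring A has oxygens at C5 and C8 para to each other, a third at C7, and is fused through C4a–C8a to the pyran oxygen. A methoxycarbene, one CO and an alkyne deliver exactly this pattern onto an enol-ether alkene. In one operation chromium carbene 15 and ethynylboronate 16 form C5–C6, C7–C8 and C8–C8a, close ring A and mark C7 with boron. The precursor is a (2S)-2-aryl-3,4-dihydro-2H-pyran with a silyl-protected C4 hydroxyl and a pentacarbonylchromium methoxycarbene on its C5, the future C4a.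

Key step: step 8

Abbreviations: TBS = tert-butyldimethylsilyl; Bpin = 4,4,5,5-tetramethyl-1,3,2-dioxaborolan-2-yl; Ar = 4-(TBS-oxy)-3-(3-methylbut-3-en-1-yl)phenyl. Compounds 8–15 use pyran numbering; 17–22 use chroman (flavan) numbering.

Assumption: the (S)-BINOL–titanium catalyst is taken to give the (2S) adduct in step 3, by analogy with its facial sense in aldehyde allylation. The sense is to be checked by chiral HPLC on the first run, and the (R)-ligand used if it is opposite.

Remark: C4 is carried as the single 2,4-cis (4S) isomer expected from step 5. It is a temporary centre and is erased in step 11.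

Step 1
Reactants: 1 3-bromo-4-hydroxybenzaldehyde
Product: 2 3-bromo-4-(TBS-oxy)benzaldehyde
Conditions: TBSCl, imidazole, CH2Cl2, 0 °C → rt
Reagents that add atoms: tert-butyldimethylsilyl chloride, CC(C)(C)[Si](C)(C)Cl
Why: Imidazole-mediated O-silylation of an acidic phenol, to which the aldehyde and the aryl bromide are inert.

Step 2
Reactants: 2 3-bromo-4-(TBS-oxy)benzaldehyde; 3 4-bromo-2-methylbut-1-ene
Product: 5 4-(TBS-oxy)-3-(3-methylbut-3-en-1-yl)benzaldehyde, via (3-methylbut-3-en-1-yl)zinc bromide 4 (not isolated)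
Conditions: 3, Zn dust, LiCl, THF, 40 °C; then 2, Pd(OAc)2 (2 mol %), SPhos (4 mol %), THF, rt → 45 °C
Reagents that add atoms: none
Why: Negishi coupling, in which LiCl-assisted zinc insertion gives a primary alkylzinc halide that leaves the aldehyde alone, and the bulky biarylphosphine makes reductive elimination outrun β-hydride elimination.

Step 3
Reactants: 5 4-(TBS-oxy)-3-(3-methylbut-3-en-1-yl)benzaldehyde; 6 Danishefsky's diene
Product: 8 (2S)-2-Ar-2,3-dihydro-4H-pyran-4-one, via Mukaiyama aldol silyl ether 7 (not isolated)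
Conditions: Ti(OiPr)4 (10 mol %), (S)-BINOL (20 mol %), 4 Å MS, Et2O, −20 °C; then TFA, CH2Cl2, 0 °C
Reagents that add atoms: none
Why: Catalytic asymmetric hetero-Diels–Alder reaction by the Mukaiyama aldol–cyclisation pathway, in which the chiral titanium binaphtholate shields one face of the bound aldehyde and so sets C2 as S, and brief acid closes the ring by oxa-Michael addition with loss of methanol.

Step 4
Reactants: 8 (2S)-2-Ar-2,3-dihydro-4H-pyran-4-one
Product: 9 (2S)-2-Ar-5-iodo-2,3-dihydro-4H-pyran-4-one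
Conditions: I2, pyridine, CH2Cl2, 0 °C → rt
Reagents that add atoms: iodine, II
Why: Electrophilic α-iodination of a vinylogous ester, whose C5 is the nucleophilic enol-ether carbon, followed by pyridine-mediated loss of the C5 proton; the isolated alkene binds iodine only reversibly.

Step 5
Reactants: 9 (2S)-2-Ar-5-iodo-2,3-dihydro-4H-pyran-4-one
Product: 10 (2S,4S)-2-Ar-5-iodo-3,4-dihydro-2H-pyran-4-ol
Conditions: NaBH4, CeCl3·7H2O, MeOH, −78 °C
Reagents that add atoms: none
Why: Luche reduction, in which CeCl3 makes the borohydride a selective 1,2-reductant of the conjugated carbonyl, and axial hydride delivery to the half-chair with the aryl group equatorial should give the 2,4-cis (4S) alcohol.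

Step 6
Reactants: 10 (2S,4S)-2-Ar-5-iodo-3,4-dihydro-2H-pyran-4-ol
Product: 11 (2S,4S)-2-Ar-5-iodo-4-(TBS-oxy)-3,4-dihydro-2H-pyran
Conditions: TBSCl, imidazole, DMF, rt
Reagents that add atoms: tert-butyldimethylsilyl chloride, CC(C)(C)[Si](C)(C)Cl
Why: Base-mediated silylation protects the allylic alcohol without ionising the acid-sensitive enol-ether allylic system, and the bulky silyl group resists migration to carbon in the next step.

Step 7
Reactants: 11 (2S,4S)-2-Ar-5-iodo-4-(TBS-oxy)-3,4-dihydro-2H-pyran; 12 Cr(CO)6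
Product: 15 pentacarbonyl{methoxy[(2S,4S)-2-Ar-4-(TBS-oxy)-3,4-dihydro-2H-pyran-5-yl]methylidene}chromium, via vinyllithium 13 (not isolated), via lithium acylpentacarbonylchromate 14 (not isolated)
Conditions: t-BuLi (2.05 equiv), Et2O, −100 °C; cold cannula into Cr(CO)6, THF, −78 → −20 °C; then Me3OBF4, CH2Cl2, 0 °C
Reagents that add atoms: trimethyloxonium tetrafluoroborate, C[O+](C)C.F[B-](F)(F)F
Why: Fischer carbene synthesis, in which iodine–lithium exchange on the vinyl iodide, addition of the vinyllithium to a CO ligand and O-methylation of the acyl chromate by the hard oxonium salt follow one another, the very low temperature being chosen because lithium on C5 lies anti to the ring C6–O1 bond and could otherwise open the ring by β-elimination.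

Step 8
Reactants: 15 pentacarbonyl{methoxy[(2S,4S)-2-Ar-4-(TBS-oxy)-3,4-dihydro-2H-pyran-5-yl]methylidene}chromium; 16 2-ethynyl-4,4,5,5-tetramethyl-1,3,2-dioxaborolane
Product: 17 (2S,4S)-2-Ar-5-methoxy-7-Bpin-4-(TBS-oxy)chroman-8-ol
Conditions: 16 (2 equiv), THF (0.05 M), 50 °C, Ar; then air, Et2O/hexane, rt
Reagents that add atoms: none
Why: Thermal loss of one CO from 15 lets 16 bind and insert into the Cr=C bond with its unsubstituted terminus at the carbene carbon (C5–C6), and CO insertion into the resulting vinylcarbene gives a chromium-bound dienylketene (C7–C8). Ring A then closes by a thermal six-electron electrocyclisation of the ketene carbon onto the enol-ether carbon C8a (C8–C8a), and enolisation of the cyclohexadienone gives the C8 phenol. The closest known reaction type is the Dötz benzannulation of alkenyl(alkoxy)carbene chromium complexes with alkynylboronates, which gives ortho-boryl hydroquinone monoethers. No stereocenter is formed, and C2 and C4 are sp3 centres remote from the metal that should not epimerise under neutral conditions at 50 °C. The step needs the boron-bearing carbon next to the CO-derived C8 and needs CO insertion in place of five-ring closure: the first follows from the steric preference that places the larger alkyne substituent beside the CO carbon and hydrogen beside the carbene carbon, and the second is favoured by the alkoxy carbene, the ether solvent and dilution, although the donor oxygen on C8a makes this the point of greatest uncertainty.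

Step 9
Reactants: 17 (2S,4S)-2-Ar-5-methoxy-7-Bpin-4-(TBS-oxy)chroman-8-ol
Product: 18 (2S,4S)-2-Ar-5-methoxy-4-(TBS-oxy)chromane-7,8-diol
Conditions: NaBO3·4H2O, degassed THF/H2O (1:1), 0 °C → rt, Ar; used crude
Reagents that add atoms: sodium perborate tetrahydrate, [Na+].[O-]OB=O.O.O.O.O
Why: Ipso-oxidation of an aryl boronate, in which the peroxoborate adds to boron, the aryl group shifts from boron to oxygen and hydrolysis frees the C7 phenol under mildly basic conditions that should spare the silyl ethers.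

Step 10
Reactants: 18 (2S,4S)-2-Ar-5-methoxy-4-(TBS-oxy)chromane-7,8-diol
Product: 19 (2S,4S)-2-Ar-5-methoxy-4,7,8-tris(TBS-oxy)chromane
Conditions: TBSCl (3 equiv), imidazole, DMAP (cat.), DMF, rt
Reagents that add atoms: tert-butyldimethylsilyl chloride, CC(C)(C)[Si](C)(C)Cl
Why: Imidazole-mediated silylation of both phenols, as is routine for catechols and gallates, masks the oxidisable catechol before C4 is oxidised.

Step 11
Reactants: 19 (2S,4S)-2-Ar-5-methoxy-4,7,8-tris(TBS-oxy)chromane
Product: 20 (2S)-2-Ar-5-methoxy-7,8-bis(TBS-oxy)chroman-4-one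
Conditions: DDQ (1.1 equiv), CH2Cl2/pH 7 phosphate buffer (10:1), 0 °C
Reagents that add atoms: none
Why: DDQ oxidation of an electron-rich benzylic silyl ether, in which hydride is abstracted from C4–H (activated by the ortho and para oxygens of ring A and by the α-silyloxy group) and the resulting silyloxycarbenium ion loses its silyl group to water to leave the ketone, while the aryl silyl ethers and the less activated C2–H should not react.

Step 12
Reactants: 20 (2S)-2-Ar-5-methoxy-7,8-bis(TBS-oxy)chroman-4-one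
Product: 21 (2S)-2-Ar-5-hydroxy-7,8-bis(TBS-oxy)chroman-4-one
Conditions: MgI2, Et2O/toluene, rt → 45 °C
Reagents that add atoms: none
Why: Chelation-directed demethylation, in which magnesium bridges the C4 carbonyl and the peri 5-methoxy oxygen so that iodide removes only that methyl group by SN2 attack, and any incidental loss of a silyl group is harmless because step 13 removes them all.

Step 13
Reactants: 21 (2S)-2-Ar-5-hydroxy-7,8-bis(TBS-oxy)chroman-4-one
Product: 22 (2S)-5,7,8-trihydroxy-2-[4-hydroxy-3-(3-methylbut-3-en-1-yl)phenyl]chroman-4-one (CNP0293707.1)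
Conditions: TBAF, AcOH (1:1.2), THF, 0 °C, Ar; mildly acidic work-up
Reagents that add atoms: none
Why: Fluoride cleaves the three aryl silyl ethers quickly, and the acetic acid buffer keeps the phenols protonated so that the flavanone should not open to the chalcone, which would racemise C2 or let the ring re-close onto the C5 oxygen.

Compound list
1 | 3-bromo-4-hydroxybenzaldehyde | O=Cc1ccc(O)c(Br)c1 | starting material
2 | 3-bromo-4-(TBS-oxy)benzaldehyde | O=Cc1ccc(O[Si](C)(C)C(C)(C)C)c(Br)c1 | intermediate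
3 | 4-bromo-2-methylbut-1-ene | C=C(C)CCBr | starting material
4 | (3-methylbut-3-en-1-yl)zinc bromide | C=C(C)CC[Zn]Br | intermediate (not isolated)
5 | 4-(TBS-oxy)-3-(3-methylbut-3-en-1-yl)benzaldehyde | C=C(C)CCc1cc(C=O)ccc1O[Si](C)(C)C(C)(C)C | intermediate
6 | Danishefsky's diene, (E)-1-methoxy-3-(trimethylsilyloxy)buta-1,3-diene | CO/C=C/C(=C)O[Si](C)(C)C | starting material
7 | (1E,5S)-5-Ar-1-methoxy-5-(trimethylsilyloxy)pent-1-en-3-one (Mukaiyama aldol silyl ether) | C=C(C)CCc1cc([C@@H](O[Si](C)(C)C)CC(=O)/C=C/OC)ccc1O[Si](C)(C)C(C)(C)C | intermediate (not isolated)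
8 | (2S)-2-Ar-2,3-dihydro-4H-pyran-4-one | C=C(C)CCc1cc([C@@H]2CC(=O)C=CO2)ccc1O[Si](C)(C)C(C)(C)C | intermediate
9 | (2S)-2-Ar-5-iodo-2,3-dihydro-4H-pyran-4-one | C=C(C)CCc1cc([C@@H]2CC(=O)C(I)=CO2)ccc1O[Si](C)(C)C(C)(C)C | intermediate
10 | (2S,4S)-2-Ar-5-iodo-3,4-dihydro-2H-pyran-4-ol | C=C(C)CCc1cc([C@@H]2C[C@H](O)C(I)=CO2)ccc1O[Si](C)(C)C(C)(C)C | intermediate
11 | (2S,4S)-2-Ar-5-iodo-4-(TBS-oxy)-3,4-dihydro-2H-pyran | C=C(C)CCc1cc([C@@H]2C[C@H](O[Si](C)(C)C(C)(C)C)C(I)=CO2)ccc1O[Si](C)(C)C(C)(C)C | intermediate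
12 | hexacarbonylchromium, Cr(CO)6 | O=C=[Cr](=C=O)(=C=O)(=C=O)(=C=O)=C=O | starting material
13 | [(2S,4S)-2-Ar-4-(TBS-oxy)-3,4-dihydro-2H-pyran-5-yl]lithium (vinyllithium) | C=C(C)CCc1cc([C@@H]2C[C@H](O[Si](C)(C)C(C)(C)C)C([Li])=CO2)ccc1O[Si](C)(C)C(C)(C)C | intermediate (not isolated)
14 | lithium pentacarbonyl{[(2S,4S)-2-Ar-4-(TBS-oxy)-3,4-dihydro-2H-pyran-5-yl]oxidomethylidene}chromate (lithium acylpentacarbonylchromate) | [Li+].C=C(C)CCc1cc([C@@H]2C[C@H](O[Si](C)(C)C(C)(C)C)C(C([O-])=[Cr](=C=O)(=C=O)(=C=O)(=C=O)=C=O)=CO2)ccc1O[Si](C)(C)C(C)(C)C | intermediate (not isolated)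
15 | pentacarbonyl{methoxy[(2S,4S)-2-Ar-4-(TBS-oxy)-3,4-dihydro-2H-pyran-5-yl]methylidene}chromium | C=C(C)CCc1cc([C@@H]2C[C@H](O[Si](C)(C)C(C)(C)C)C(C(OC)=[Cr](=C=O)(=C=O)(=C=O)(=C=O)=C=O)=CO2)ccc1O[Si](C)(C)C(C)(C)C | intermediate
16 | 2-ethynyl-4,4,5,5-tetramethyl-1,3,2-dioxaborolane (ethynylboronic acid pinacol ester) | C#CB1OC(C)(C)C(C)(C)O1 | starting material
17 | (2S,4S)-2-Ar-5-methoxy-7-Bpin-4-(TBS-oxy)chroman-8-ol | C=C(C)CCc1cc([C@@H]2C[C@H](O[Si](C)(C)C(C)(C)C)c3c(OC)cc(B4OC(C)(C)C(C)(C)O4)c(O)c3O2)ccc1O[Si](C)(C)C(C)(C)C | intermediate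
18 | (2S,4S)-2-Ar-5-methoxy-4-(TBS-oxy)chromane-7,8-diol | C=C(C)CCc1cc([C@@H]2C[C@H](O[Si](C)(C)C(C)(C)C)c3c(OC)cc(O)c(O)c3O2)ccc1O[Si](C)(C)C(C)(C)C | intermediate
19 | (2S,4S)-2-Ar-5-methoxy-4,7,8-tris(TBS-oxy)chromane | C=C(C)CCc1cc([C@@H]2C[C@H](O[Si](C)(C)C(C)(C)C)c3c(OC)cc(O[Si](C)(C)C(C)(C)C)c(O[Si](C)(C)C(C)(C)C)c3O2)ccc1O[Si](C)(C)C(C)(C)C | intermediate
20 | (2S)-2-Ar-5-methoxy-7,8-bis(TBS-oxy)chroman-4-one | C=C(C)CCc1cc([C@@H]2CC(=O)c3c(OC)cc(O[Si](C)(C)C(C)(C)C)c(O[Si](C)(C)C(C)(C)C)c3O2)ccc1O[Si](C)(C)C(C)(C)C | intermediate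
21 | (2S)-2-Ar-5-hydroxy-7,8-bis(TBS-oxy)chroman-4-one | C=C(C)CCc1cc([C@@H]2CC(=O)c3c(O)cc(O[Si](C)(C)C(C)(C)C)c(O[Si](C)(C)C(C)(C)C)c3O2)ccc1O[Si](C)(C)C(C)(C)C | intermediate
22 | (2S)-5,7,8-trihydroxy-2-[4-hydroxy-3-(3-methylbut-3-en-1-yl)phenyl]chroman-4-one | C=C(C)CCc1cc([C@@H]2CC(=O)c3c(O)cc(O)c(O)c3O2)ccc1O | target

Total step count: 13. Longest linear sequence: 13 steps (1 → 22); compounds 3, 6, 12 and 16 are purchased.

Steps most likely to fail

1. Step 8. The terminal alkynylboronate may oligomerise or lose boron at 50 °C before it inserts, or the electron-rich enol-ether carbene may stop after alkyne insertion and close a five-membered ring without taking up CO. Fallback: the boron is carried as a four-coordinate group that is not Lewis acidic, so the alkyne behaves as a plain hindered terminal alkyne. Carbene 15 is heated in THF at 50–60 °C with ethynylboronic acid N-methyliminodiacetate and should give (2S,4S)-2-Ar-5-methoxy-7-(N-methyliminodiacetato)boryl-4-(TBS-oxy)chroman-8-ol F1. NaBO3·4H2O in THF/H2O then releases and oxidises the boron in one flask, and the route is rejoined at 18.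

2. Step 7. Vinyllithium 13 may open the ring by anti β-elimination of the ring alkoxide before the sparingly soluble Cr(CO)6 captures it, or the neighbouring silyl group may migrate from oxygen to carbon on warming. Fallback without any vinyl anion: iodide 11 is hydroxycarbonylated (Pd(PPh3)4, CO 1 atm, Et3N, THF/H2O, 50 °C) to (2S,4S)-2-Ar-4-(TBS-oxy)-3,4-dihydro-2H-pyran-5-carboxylic acid F2. 1-Chloro-N,N,2-trimethylprop-1-en-1-amine in CH2Cl2 at 0 °C converts it under neutral conditions into the acid chloride F3. This is added at −78 °C to Na2Cr(CO)5 (from Cr(CO)6 and NaC10H8 in THF) to give the sodium acylpentacarbonylchromate F4. Methylation with Me3OBF4 in CH2Cl2 at 0 °C rejoins the route at 15.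

3. Step 11. DDQ may over-oxidise (dehydrogenation across C2–C3 of the new flavanone, or attack at C2–H) or strip silyl groups from ring A oxidatively. Fallback in two stages: from 19, HF·pyridine buffered with excess pyridine in THF at 0 °C should cleave the alkyl silyl ether at C4 faster than the three aryl silyl ethers and give (2S,4S)-2-Ar-5-methoxy-7,8-bis(TBS-oxy)chroman-4-ol F5. Activated MnO2 in CH2Cl2 at rt (or Dess–Martin periodinane buffered by NaHCO3) then oxidises the benzylic alcohol, and the route is rejoined at 20.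

Further compounds
F1 | step 8 | (2S,4S)-2-Ar-5-methoxy-7-(N-methyliminodiacetato)boryl-4-(TBS-oxy)chroman-8-ol | C=C(C)CCc1cc([C@@H]2C[C@H](O[Si](C)(C)C(C)(C)C)c3c(OC)cc([B-]45OC(=O)C[N+]4(C)CC(=O)O5)c(O)c3O2)ccc1O[Si](C)(C)C(C)(C)C
F2 | step 7 | (2S,4S)-2-Ar-4-(TBS-oxy)-3,4-dihydro-2H-pyran-5-carboxylic acid | C=C(C)CCc1cc([C@@H]2C[C@H](O[Si](C)(C)C(C)(C)C)C(C(=O)O)=CO2)ccc1O[Si](C)(C)C(C)(C)C
F3 | step 7 | (2S,4S)-2-Ar-4-(TBS-oxy)-3,4-dihydro-2H-pyran-5-carbonyl chloride | C=C(C)CCc1cc([C@@H]2C[C@H](O[Si](C)(C)C(C)(C)C)C(C(=O)Cl)=CO2)ccc1O[Si](C)(C)C(C)(C)C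
F4 | step 7 | sodium pentacarbonyl{[(2S,4S)-2-Ar-4-(TBS-oxy)-3,4-dihydro-2H-pyran-5-yl]oxidomethylidene}chromate | [Na+].C=C(C)CCc1cc([C@@H]2C[C@H](O[Si](C)(C)C(C)(C)C)C(C([O-])=[Cr](=C=O)(=C=O)(=C=O)(=C=O)=C=O)=CO2)ccc1O[Si](C)(C)C(C)(C)C
F5 | step 11 | (2S,4S)-2-Ar-5-methoxy-7,8-bis(TBS-oxy)chroman-4-ol | C=C(C)CCc1cc([C@@H]2C[C@H](O)c3c(OC)cc(O[Si](C)(C)C(C)(C)C)c(O[Si](C)(C)C(C)(C)C)c3O2)ccc1O[Si](C)(C)C(C)(C)C
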